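A leftover was what I wanted from these flasks: how much substrate still stands once the dissolved gas has killed the catalyst.

    gas phase ⇌ dissolved gas, rate k1*(csat - [dissolved gas]) (k1 = 2.1 /s, csat = 11 mM)
    substrate + dissolved gas + free catalyst ⇌ free catalyst + product (K2 = 830 /M, k2 = 460 /M²/s, Ea2 = 35.0 kJ/mol, ΔH2 = 8.00 kJ/mol)
    dissolved gas + free catalyst → spent catalyst (k3 = 12 /M/s, Ea3 = 47.0 kJ/mol)
    (constants at 50 °C)

in all of them: substrate 0.30 M; gas phase 11 mM (held); free catalyst 33 mM; time 20 s
- north-west: temperature 50 °C
- south-west: temperature 75 °C
- west: temperature 100 °C

- at the start none of the gas is dissolved
- the constants hold at 50 °C; other temperatures follow from the activation energies and enthalpies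

1. which of these there is most of at the end, counted by the substrate in it, north-west (product / substrate)
2. which of these there is most of at the end, counted by the substrate in it, south-west (product / substrate)
3. which of these there is most of at the end, counted by the substrate in it, west (product / substrate)
4. final amount of the leader among these, as a percentage of the substrate charged, in north-west
5. final amount of the leader among these, as a percentage of the substrate charged, in south-west
6. final amount of the leader among these, as a percentage of the substrate charged, in west

The product step and the death step use the same partners, dissolved gas and free catalyst, so these cancel in the ratio of the forward rates. Each catalyst lost then goes with [substrate] times the product rate constant over the death rate constant of substrate turned over. Integrating, the logarithm of [substrate] falls in proportion to the catalyst lost. I therefore named the budget, the selectivity factor (the ratio of the two rate constants) times the catalyst charged, 1.27. Once the charged catalyst is lost, the product share has a ceiling of one minus the exponential of minus the budget, with the way back not counted. Product passes substrate at a budget of 0.693, and this is the crossing I looked for. Beside the budget I set the catalyst life at saturated dissolved gas, the reciprocal of the death rate constant times csat.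

- north-west, 50 °C: budget 1.27, ceiling 71.8%, life 7.58 s
- south-west, 75 °C: budget 0.918, ceiling 60.1%, life 2.16 s
- west, 100 °C: budget 0.695, ceiling 50.1%, life 0.727 s

The death step has the higher activation energy, so the budget of west is smaller than that of north-west. North-west has 2.64 lives in its time and a budget well above the crossing, so I expected product ahead, below 71.8%. South-west has 9.27 lives and still clears the crossing, so I again expected product, below 60.1%. West has 27.5 lives, but its budget stands on the crossing. In north-west at the start, the forward product step alone would halve dissolved gas in 0.15 s, faster than the gas crossing refills it in 0.330 s, so I expected [dissolved gas] to run below saturation there and the way back to take some product. Assuming the same in west, even a small loss to it puts that flask on the substrate side, and that was my call.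

The forecast said product at 55%, product at 53% and substrate at 57%, allowing for “the reverse reaction at low dissolved gas”.

The flasks gave product at 57.8%, product at 55.5% and substrate at 54.2%. West's product, 45.8%, stood 4.3 percentage points under its ceiling from budget 0.695, with spent catalyst at >99.9%. A neighbouring flask is west with 0.020 M of free catalyst. Its budget is 0.421, under the crossing, and its ceiling is 34.4%. That flask ended with 67% substrate and 32.8% product.

The constants used here are assumed; the flask was simulated.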